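The runs are calculated on assumed constants; the scatter is artificial.

**The species followed.** The intermediate was the species I had to follow, through five flasks that differ in their coupling partner.

in all of them: protic impurity 1.15 mM
- blue: starting material 15 mM; coupling partner 2.5 mM; run made earlier
- midnight: starting material 23 mM; coupling partner 2.50 mM; time 2.5 d
- dawn: starting material 23 mM; coupling partner 8.00 mM; time 2.5 d
- dusk: starting material 23 mM; coupling partner 25.0 mM; time 2.5 d
- summer: starting material 23 mM; coupling partner 80.0 mM; time 2.5 d
- spring: starting material 23 mM; coupling partner 200 mM; time 2.5 d

- blue (time / h: intermediate / %, product / %): 3.00: 4.5, 0; 4.00: 2.9, 0.1; 6.00: 6.3, 0; 10.0: 7.1, 2.7; 15.0: 7.4, 6.3; 25.0: 8.6, 6.3; 40.0: 5.2, 11.5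

(scatter of a reading: 1 percentage point)

1. amount of intermediate at the end, in percent of the starting material charged for midnight, dawn, dusk, summer, spring, in this order
2. how the row runs (rises, then falls / falls, then rises / hardly changes / rises all the way / falls all the way)

- "hardly changes" means that all values lie within two and a half points (for a concentration: within two and a half percent of the largest)

**First way.** In the blue run, intermediate plus product reached 2.50 mM at 40.0 h, against 2.5 mM of coupling partner charged, so I treated the partner there as the limiting reagent. Between 10.0 h and 40.0 h, I divided the product gained by the area under the intermediate curve and obtained 0.0400 h⁻¹. This reading is the first-order decay constant of the intermediate, the product formed per hour per unit of intermediate standing.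

**Second way.** The fall of the intermediate from 8.6% at 25.0 h to 5.2% at 40.0 h gave a smaller constant, 0.0335 h⁻¹. But intermediate plus product read 14.9% and then 16.7% over those hours, a rise of 1.8 percentage points against a scatter of 1 point per reading, so intermediate may still have been arriving, and the fall may be a net figure. I took the second way as the one that cheats, and I kept the first.

**My reckoning.** Over 2.5 d, the surviving fraction is 0.0905. Dating all the intermediate from time zero, I reckoned 9.05% for spring, where [coupling partner] far exceeds [starting material]. For midnight, the partner caps the intermediate at 10.9%, which leaves 0.986%. At dusk, the partner charge lies just above the starting material, so I expected both to thin together, a late feed, younger intermediate and the top of the row.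

**The forecast.** The forecast gave 1.5%, 4.5%, 14%, 10% and 9.5%, a row that rises, then falls, saying of dusk that “formation is slow and late”. Its midnight and spring figures stand above mine.

**The result.**

    starting material + coupling partner → intermediate + by-product (k = 5.93 L mol⁻¹ h⁻¹)
    intermediate → product (k = 0.0357 h⁻¹)
    starting material + protic impurity → quenched substrate (k = 27.3 L mol⁻¹ h⁻¹)

The flasks gave 1.79%, 6.12%, 17.3%, 12.4% and 11.9%, a row that rises, then falls, and the forecast held within its margin. The step from starting material and protic impurity to quenched substrate makes no difference to the spring figure. Summer held 0% of its starting material and 36.1% of intermediate at 1.25 d; carried over the remaining time, 0.0400 h⁻¹ predicts 10.9% at the end, and summer held 12.4%. For spring, with 0% of its starting material and 34.6% of intermediate at 1.25 d, the same constant predicts 10.4%, and spring held 11.9% at 2.50 d.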